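The readings stem from a simulated flask with made-up constants, noise included.

The constants are hidden, so the two earlier runs have to stand in for them.

| flask | starting material | second substrate | coupling partner | free catalyst | remark | time |
|---|---|---|---|---|---|---|
| birch | 0.50 mM | 1 equiv | 1.1 equiv | 0.5 mol% | run made earlier |  |
| cedar | 0.50 mM | 1 equiv | 3.3 equiv | 0.5 mol% | run made earlier |  |
| west | 0.50 mM | 1.00 equiv | 0.800 equiv | 0.5 mol% |  | 3.0 min |
| south | 0.50 mM | 1.00 equiv | 1.20 equiv | 0.5 mol% |  | 3.0 min |
| north-east | 0.50 mM | 1.00 equiv | 2.00 equiv | 0.5 mol% |  | 3.0 min |
| south-east | 0.50 mM | 1.00 equiv | 2.50 equiv | 0.5 mol% |  | 3.0 min |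

| run | time / s | target / % |
|---|---|---|
| birch | 12.0 | 12.4 |
| birch | 30.0 | 19.6 |
| birch | 60.0 | 25.5 |
| birch | 90.0 | 23.0 |
| birch | 120 | 25.5 |
| cedar | 12.0 | 17.6 |
| cedar | 30.0 | 20.1 |
| cedar | 60.0 | 18.4 |
| cedar | 90.0 | 13.2 |
| cedar | 120 | 9.8 |

(each reading ± 1 percentage point)

- the earlier runs were read with a standard deviation of 1 percentage point
- candidate steps: coupling partner + catalyst intermediate B -> free catalyst + second product; second substrate + free catalyst <-> catalyst intermediate B; coupling partner + catalyst intermediate A -> free catalyst + target; starting material + free catalyst <-> catalyst intermediate A; coupling partner + target -> over-reaction product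
- "hardly changes" means that all values lie within two and a half points (for a concentration: within two and a half percent of the largest)

- amount of target at the end, in percent of the starting material charged for west, south, north-east, south-east, in this order
- how that number moves from the first to the last of them (falls all the way / hardly changes / falls, then rises / rises all the way / rises, then falls)

Here is the quick number, with a test of the hunch that more coupling partner means more target.

1. Coupling partner is paid out by 3 paths: on catalyst intermediate A to give target, on catalyst intermediate B to give second product, and on target to give over-reaction product.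

2. The last 3 birch readings average 24.7% of target, level at the scatter of 1 percentage point. The birch charge divided by that level gives 4.46. This is the partner price, the equivalents of coupling partner charged per equivalent of target standing.

3. Held fixed at the birch price, this reckoning puts west at 17.9% and south at 26.9%. So at the low end of the row the reckoning goes with the hunch.

4. Cedar carries more coupling partner than south-east. Its highest reading, 20.1%, lies below the birch level. Its last reading, still falling, costs 33.7, above the birch price.

5. From birch to cedar the price read off the runs climbs, so this reckoning expects a rise, then a fall. It puts no figure on north-east or south-east.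

The forecast reads 20%, 25%, 21.5% and 17%, so rises, then falls, on the ground that at 2.00 equiv “over-reaction eats in”. It stands above the price reckoning for west and below it for south.

The flasks give 21.2%, 26.5%, 29.5% and 25.6%, so rises, then falls.

    coupling partner + catalyst intermediate B → free catalyst + second product (k = 2.80 × 10⁵ M⁻¹ s⁻¹)
    second substrate + free catalyst ⇌ catalyst intermediate B (K = 680 M⁻¹, k = 42000 M⁻¹ s⁻¹)
    coupling partner + catalyst intermediate A → free catalyst + target (k = 9100 M⁻¹ s⁻¹)
    starting material + free catalyst ⇌ catalyst intermediate A (K = 14000 M⁻¹, k = 25000 M⁻¹ s⁻¹)
    coupling partner + target → over-reaction product (k = 80.0 M⁻¹ s⁻¹)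

Coupling partner, the limiting reagent, is down to 0.756% of its charge in south-east at 3.00 min. South-east has paid a price of 9.77, above the 3.77 of west. South-east pays this because the partner couples target on to over-reaction product: with that path taken away, south-east holds 99.6% of target against 25.6%, a price of 2.51. South-east ends with 62.8% of over-reaction product.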